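**Plan**
- Retrosynthesis: the butenolide is opened by taking out CO2, cutting ring O1–C5 and C2–C3, to leave the linear ethyl ynone 27. Ring C4(OH)/C5(=C1′H) is a masked C(=O)–C≡C and C3(CH3) is the enolisable CH2 of the ethyl ketone, so the O1–C2(=O) unit is exactly one CO2.
- Further cuts: the C3–C4 acyl bond (acetylide + propionyl Weinreb amide), the C4′–C5′ bond at the allylic CH2 of the E-alkene (allyl chloride + Grignard), and the C12′–C13′ bond next to the furan (tosylate + furylmethyl Grignard).
- Forward: (R)-linalool gives the left half 12 (hydroboration, tosylation, allylic oxidation, furylmethyl coupling, chloride). (S)-4-(trimethylsilyl)but-3-yn-2-ol gives the right half 21 (mesylate, malonate SN2, decarboxylation, reduction, bromide). The halves are coupled, the alkyne is unmasked and acylated, and the butenolide, the only ring made, is closed last.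
- Stereochemistry: C10′ is the linalool carbinol carried unchanged; C2′ comes from the purchased alkynol through one SN2 inversion; the 6′E alkene comes from E-selective oxidation of linalool's terminal methyl; the 5Z alkene comes from anti-addition across the alkyne in the key step.
- The key-step precursor needs no protecting group, tether or change of oxidation level; tertiary OH, furan and both stereocentres are carried free.

Key step: step 15

Assumption: (R)-(−)-linalool and (S)-4-(trimethylsilyl)but-3-yn-2-ol are bought in high enantiomeric purity; the two remote stereocentres are set independently, so the stereochemical purity of the target is bounded by these two materials.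

**Step 1**
Reactants: 1 (R)-(−)-linalool
Product: 3 (R)-3,7-dimethyloct-6-ene-1,3-diol, via B-alkyl-9-BBN adduct 2 (not isolated)
Conditions: 9-BBN (1.5 equiv), THF, 0 °C → rt; then 3 M NaOH, 30% H2O2, 0 °C → rt
Reagents that add atoms: hydrogen peroxide, OO
Why: Hydroboration–oxidation: 9-BBN should add to the monosubstituted vinyl group (boron at the terminal carbon) far faster than to the trisubstituted alkene or the hindered tertiary O–H, and the carbinol stereocentre taken from 1 is not touched.

**Step 2**
Reactants: 3 (R)-3,7-dimethyloct-6-ene-1,3-diol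
Product: 4 (R)-3-hydroxy-3,7-dimethyloct-6-en-1-yl 4-methylbenzenesulfonate
Conditions: TsCl (1.1 equiv), Et3N, DMAP (cat.), CH2Cl2, 0 °C
Reagents that add atoms: 4-toluenesulfonyl chloride, Cc1ccc(cc1)S(Cl)(=O)=O
Why: Chemoselective O-sulfonylation: the primary hydroxyl reacts with TsCl while the tertiary carbinol is too hindered, and the mild amine base should not trigger oxetane formation.

**Step 3**
Reactants: 4 (R)-3-hydroxy-3,7-dimethyloct-6-en-1-yl 4-methylbenzenesulfonate
Product: 5 (3R,6E)-3,8-dihydroxy-3,7-dimethyloct-6-en-1-yl 4-methylbenzenesulfonate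
Conditions: SeO2 (0.5 equiv), t-BuOOH (2 equiv), CH2Cl2, 0 °C → rt; then NaBH4, MeOH, 0 °C
Reagents that add atoms: selenium dioxide, O=[Se]=O; tert-butyl hydroperoxide, CC(C)(C)OO
Why: Riley allylic oxidation (ene reaction then [2,3]-sigmatropic shift of the allylseleninic acid) should hydroxylate the (E)-methyl group of the trisubstituted alkene selectively to give the E-allylic alcohol, the borohydride finish returning any over-oxidised enal to 5.

**Step 4**
Reactants: 6 furan-3-ylmethanol
Product: 8 3-(chloromethyl)furan, via furan-3-ylmethyl mesylate 7 (not isolated)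
Conditions: MsCl, LiCl, 2,4,6-collidine, DMF, 0 °C; used directly
Reagents that add atoms: lithium chloride, [Li+].[Cl-]
Why: One-pot mesylation and chloride displacement (SN2) of a hetero-benzylic alcohol under buffered, non-acidic conditions that the acid-sensitive furan should tolerate.

**Step 5**
Reactants: 5 (3R,6E)-3,8-dihydroxy-3,7-dimethyloct-6-en-1-yl 4-methylbenzenesulfonate; 8 3-(chloromethyl)furan
Product: 10 (2E,6S)-9-(furan-3-yl)-2,6-dimethylnon-2-ene-1,6-diol, via furan-3-ylmethylmagnesium chloride 9 (not isolated)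
Conditions: 8, Mg, THF, rt (→ 9, 3.5 equiv); then 5, Li2CuCl4 (5 mol %), THF, −78 → 0 °C
Reagents that add atoms: none
Why: Copper-catalysed sp3–sp3 cross-coupling of a Grignard reagent with a primary tosylate, in which the furylmethyl reagent is expected to bond through its exocyclic CH2; two equivalents of 9 only deprotonate the hydroxyls, and the carbinol centre is unchanged (its descriptor becomes S purely by CIP ranking).

**Step 6**
Reactants: 10 (2E,6S)-9-(furan-3-yl)-2,6-dimethylnon-2-ene-1,6-diol
Product: 12 (4S,7E)-9-chloro-1-(furan-3-yl)-4,8-dimethylnon-7-en-4-ol, via allylic mesylate 11 (not isolated)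
Conditions: MsCl, LiCl, 2,4,6-collidine, DMF, 0 °C
Reagents that add atoms: lithium chloride, [Li+].[Cl-]
Why: Selective conversion of the primary allylic alcohol into the chloride by SN2 displacement of the in-situ mesylate, which should occur without allylic transposition, E/Z change or reaction at the tertiary alcohol.

**Step 7**
Reactants: 13 (S)-4-(trimethylsilyl)but-3-yn-2-ol
Product: 14 (S)-4-(trimethylsilyl)but-3-yn-2-yl methanesulfonate
Conditions: MsCl, Et3N, CH2Cl2, −40 → 0 °C; used crude
Reagents that add atoms: methanesulfonyl chloride, CS(Cl)(=O)=O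
Why: Mesylation at oxygen activates the propargylic carbinol without breaking the C–O bond, so the S configuration is retained.

**Step 8**
Reactants: 14 (S)-4-(trimethylsilyl)but-3-yn-2-yl methanesulfonate; 15 di-tert-butyl malonate
Product: 17 di-tert-butyl (S)-2-[4-(trimethylsilyl)but-3-yn-2-yl]malonate, via sodium di-tert-butyl malonate 16 (not isolated)
Conditions: 15, NaH, THF–DMF, 0 °C; then 14, rt → 45 °C
Reagents that add atoms: none
Why: SN2 alkylation of a soft stabilised carbanion at the activated secondary propargylic mesylate should go with clean inversion (the C-silyl group discouraging SN2′ attack), which sets the propargylic methyl stereocentre; the letter stays S only because the CIP ranking of the substituents changes.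

**Step 9**
Reactants: 17 di-tert-butyl (S)-2-[4-(trimethylsilyl)but-3-yn-2-yl]malonate
Product: 19 (S)-3-methyl-5-(trimethylsilyl)pent-4-ynoic acid, via malonic acid 18 (not isolated)
Conditions: TFA, CH2Cl2, 0 °C → rt; evaporate; then xylenes, 140 °C
Reagents that add atoms: none
Why: Acidolysis of both tert-butyl esters followed by thermal decarboxylation of the malonic acid (cyclic six-membered transition state) gives the monoacid under conditions that, unlike a basic or salt-mediated dealkoxycarbonylation, should keep the alkynyl–silicon bond and the β-stereocentre.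

**Step 10**
Reactants: 19 (S)-3-methyl-5-(trimethylsilyl)pent-4-ynoic acid
Product: 20 (S)-3-methyl-5-(trimethylsilyl)pent-4-yn-1-ol
Conditions: LiAlH4, Et2O, 0 °C → rt; Rochelle-salt work-up
Reagents that add atoms: none
Why: Hydride reduction of the carboxylic acid to the primary alcohol; the silyl alkyne has no nearby hydroxyl to direct hydroalumination and should be retained.

**Step 11**
Reactants: 20 (S)-3-methyl-5-(trimethylsilyl)pent-4-yn-1-ol
Product: 21 (S)-(5-bromo-3-methylpent-1-yn-1-yl)trimethylsilane
Conditions: CBr4, PPh3, CH2Cl2, 0 °C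
Reagents that add atoms: carbon tetrabromide, BrC(Br)(Br)Br
Why: Appel reaction: bromide displaces the alkoxyphosphonium at the primary carbon under neutral conditions that leave the C–Si bond and the stereocentre intact.

**Step 12**
Reactants: 12 (4S,7E)-9-chloro-1-(furan-3-yl)-4,8-dimethylnon-7-en-4-ol; 21 (S)-(5-bromo-3-methylpent-1-yn-1-yl)trimethylsilane
Product: 23 (4S,7E,12S)-1-(furan-3-yl)-4,8,12-trimethyl-14-(trimethylsilyl)tetradec-7-en-13-yn-4-ol, via Grignard reagent 22 (not isolated)
Conditions: 21, Mg, THF, 40 °C (→ 22, 1.3 equiv); 12, i-PrMgCl (1.0 equiv), THF, −78 °C; then 22, Li2CuCl4 (5 mol %), −78 → −20 °C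
Reagents that add atoms: none
Why: Copper-catalysed Grignard cross-coupling with a primary allylic chloride, which with Li2CuCl4 in THF at low temperature should occur at the α-carbon with retention of the E geometry, the tertiary hydroxyl being held as its magnesium alkoxide so that the chiral Grignard reagent is not consumed; no stereocentre is formed.

**Step 13**
Reactants: 23 (4S,7E,12S)-1-(furan-3-yl)-4,8,12-trimethyl-14-(trimethylsilyl)tetradec-7-en-13-yn-4-ol
Product: 24 (4S,7E,12S)-1-(furan-3-yl)-4,8,12-trimethyltetradec-7-en-13-yn-4-ol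
Conditions: K2CO3, MeOH, rt
Reagents that add atoms: none
Why: Methanolysis of the alkynyl–silicon bond (methoxide at silicon, protonation of the acetylide) is selective for C(sp)–Si and should leave the non-acidic propargylic methine configurationally intact.

**Step 14**
Reactants: 24 (4S,7E,12S)-1-(furan-3-yl)-4,8,12-trimethyltetradec-7-en-13-yn-4-ol; 25 N-methoxy-N-methylpropanamide
Product: 27 (6S,10E,14S)-17-(furan-3-yl)-14-hydroxy-6,10,14-trimethylheptadec-10-en-4-yn-3-one, via dilithio alkoxide-acetylide 26 (not isolated)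
Conditions: n-BuLi (2.1 equiv), THF, −78 °C; then 25, −78 → 0 °C; sat. NH4Cl
Reagents that add atoms: none
Why: Weinreb ketone synthesis: the lithium acetylide adds once to the N-methoxy-N-methylamide to give a chelated tetrahedral intermediate that collapses to the ynone only on work-up, the second equivalent of base merely holding the carbinol as its alkoxide.

**Step 15**
Reactants: 27 (6S,10E,14S)-17-(furan-3-yl)-14-hydroxy-6,10,14-trimethylheptadec-10-en-4-yn-3-one
Product: 29 (5Z)-5-[(2S,6E,10S)-13-(furan-3-yl)-10-hydroxy-2,6,10-trimethyltridec-6-en-1-ylidene]-4-hydroxy-3-methylfuran-2(5H)-one, via β-keto carboxylate 28 (not isolated)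
Conditions: AgOAc (10 mol %), DBU (2 equiv; MTBD if enolisation is slow), CO2 (1.0 MPa), MeCN, 25 °C; then 1 M HCl
Reagents that add atoms: carbon dioxide, O=C=O
Why: The base forms the α′-enolate at C2 of the ethyl ketone, which captures CO2 to give β-keto carboxylate 28; Ag(I) then π-activates the C4≡C5 bond, the carboxylate oxygen adds to C4 anti to silver, and protodeargentation of the alkenylsilver followed by enolisation of the ring ketone should deliver the 4-hydroxybutenolide. The closest known reaction type is the silver-catalysed carboxylative cyclisation of conjugated ynones with CO2 to 5-ylidene tetronic acids (and of alkynyl ketones to ylidene γ-lactones). The one ring formed closes 5-exo-dig, oxygen bonding to the alkyne carbon next to the carbonyl. No sp3 stereocentre is created; the exocyclic alkene geometry is controlled by the anti oxy-argentation and stereoretentive protonation, which put the ring oxygen and the side chain cis (Z). The step needs α′- over γ-deprotonation and 5-exo over 6-endo (pyranone) closure: the first is secured by the more acidic, unhindered ketone CH2 against the tertiary propargylic methine with CO2 buffering the free base, the second by the soft π-acid and the O–C(=O)–C–C(=O) tether that holds oxygen over C4. The furan, trisubstituted alkene, tertiary alcohol and both stereocentres are not addressed by Ag(I)/CO2 and should pass unchanged.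

**Compound list**
1 | (R)-(−)-linalool | CC(C)=CCC[C@@](C)(O)C=C | starting material
2 | B-alkyl-9-BBN adduct of linalool | CC(C)=CCC[C@@](C)(O)CCB1C2CCCC1CCC2 | intermediate (not isolated)
3 | (R)-3,7-dimethyloct-6-ene-1,3-diol | CC(C)=CCC[C@@](C)(O)CCO | intermediate
4 | (R)-3-hydroxy-3,7-dimethyloct-6-en-1-yl 4-methylbenzenesulfonate | CC(C)=CCC[C@@](C)(O)CCOS(=O)(=O)c1ccc(C)cc1 | intermediate
5 | (3R,6E)-3,8-dihydroxy-3,7-dimethyloct-6-en-1-yl 4-methylbenzenesulfonate | OC/C(C)=C/CC[C@@](C)(O)CCOS(=O)(=O)c1ccc(C)cc1 | intermediate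
6 | furan-3-ylmethanol | OCc1ccoc1 | starting material
7 | furan-3-ylmethyl methanesulfonate | CS(=O)(=O)OCc1ccoc1 | intermediate (not isolated)
8 | 3-(chloromethyl)furan | ClCc1ccoc1 | intermediate
9 | furan-3-ylmethylmagnesium chloride | Cl[Mg]Cc1ccoc1 | intermediate (not isolated)
10 | (2E,6S)-9-(furan-3-yl)-2,6-dimethylnon-2-ene-1,6-diol | OC/C(C)=C/CC[C@@](C)(O)CCCc1ccoc1 | intermediate
11 | (2E,6S)-9-(furan-3-yl)-6-hydroxy-2,6-dimethylnon-2-en-1-yl methanesulfonate | CS(=O)(=O)OC/C(C)=C/CC[C@@](C)(O)CCCc1ccoc1 | intermediate (not isolated)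
12 | (4S,7E)-9-chloro-1-(furan-3-yl)-4,8-dimethylnon-7-en-4-ol | ClC/C(C)=C/CC[C@@](C)(O)CCCc1ccoc1 | intermediate
13 | (S)-4-(trimethylsilyl)but-3-yn-2-ol | C[C@H](O)C#C[Si](C)(C)C | starting material
14 | (S)-4-(trimethylsilyl)but-3-yn-2-yl methanesulfonate | C[C@H](OS(C)(=O)=O)C#C[Si](C)(C)C | intermediate
15 | di-tert-butyl malonate | CC(C)(C)OC(=O)CC(=O)OC(C)(C)C | starting material
16 | sodium di-tert-butyl malonate | [Na+].CC(C)(C)OC(=O)[CH-]C(=O)OC(C)(C)C | intermediate (not isolated)
17 | di-tert-butyl (S)-2-[4-(trimethylsilyl)but-3-yn-2-yl]malonate | C[Si](C)(C)C#C[C@@H](C)C(C(=O)OC(C)(C)C)C(=O)OC(C)(C)C | intermediate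
18 | (S)-2-[4-(trimethylsilyl)but-3-yn-2-yl]malonic acid | C[Si](C)(C)C#C[C@@H](C)C(C(=O)O)C(=O)O | intermediate (not isolated)
19 | (S)-3-methyl-5-(trimethylsilyl)pent-4-ynoic acid | C[Si](C)(C)C#C[C@@H](C)CC(=O)O | intermediate
20 | (S)-3-methyl-5-(trimethylsilyl)pent-4-yn-1-ol | C[Si](C)(C)C#C[C@@H](C)CCO | intermediate
21 | (S)-(5-bromo-3-methylpent-1-yn-1-yl)trimethylsilane | C[Si](C)(C)C#C[C@@H](C)CCBr | intermediate
22 | (S)-[3-methyl-5-(trimethylsilyl)pent-4-yn-1-yl]magnesium bromide | C[Si](C)(C)C#C[C@@H](C)CC[Mg]Br | intermediate (not isolated)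
23 | (4S,7E,12S)-1-(furan-3-yl)-4,8,12-trimethyl-14-(trimethylsilyl)tetradec-7-en-13-yn-4-ol | C[Si](C)(C)C#C[C@@H](C)CCC/C(C)=C/CC[C@@](C)(O)CCCc1ccoc1 | intermediate
24 | (4S,7E,12S)-1-(furan-3-yl)-4,8,12-trimethyltetradec-7-en-13-yn-4-ol | C#C[C@@H](C)CCC/C(C)=C/CC[C@@](C)(O)CCCc1ccoc1 | intermediate
25 | N-methoxy-N-methylpropanamide | CCC(=O)N(C)OC | starting material
26 | dilithio alkoxide-acetylide of 24 | [Li]C#C[C@@H](C)CCC/C(C)=C/CC[C@@](C)(O[Li])CCCc1ccoc1 | intermediate (not isolated)
27 | (6S,10E,14S)-17-(furan-3-yl)-14-hydroxy-6,10,14-trimethylheptadec-10-en-4-yn-3-one | CCC(=O)C#C[C@@H](C)CCC/C(C)=C/CC[C@@](C)(O)CCCc1ccoc1 | intermediate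
28 | (6S,10E,14S)-17-(furan-3-yl)-14-hydroxy-2,6,10,14-tetramethyl-3-oxoheptadec-10-en-4-ynoic acid (present as its amidinium or silver carboxylate; C2 unresolved) | CC(C(=O)O)C(=O)C#C[C@@H](C)CCC/C(C)=C/CC[C@@](C)(O)CCCc1ccoc1 | intermediate (not isolated)
29 | (5Z)-5-[(2S,6E,10S)-13-(furan-3-yl)-10-hydroxy-2,6,10-trimethyltridec-6-en-1-ylidene]-4-hydroxy-3-methylfuran-2(5H)-one | CC1=C(O)/C(=C/[C@@H](C)CCC/C(C)=C/CC[C@@](C)(O)CCCc2ccoc2)OC1=O | target

**Step count**
Total: 15 steps. Longest linear sequence: 9 steps (1 → 3 → 4 → 5 → 10 → 12 → 23 → 24 → 27 → 29; the branch from 13 is also 9).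

**Steps most likely to fail**

Step 15. Under the amine base the ynone may lose its γ-proton (the propargylic methine) in competition with α′-enolisation. That would erode the C6 configuration or isomerise the ynone to allenyl or dienyl ketones. The base may also add in conjugate fashion, or the reversible carboxylation may not keep pace, so that little carboxylate reaches the silver-mediated closure.

The fallback builds the carboxyl carbon by aldol addition and oxidation instead of CO2 capture. It sets out from alkyne 24 and comes back at carboxylate 28.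
- Deprotonation of 24 as in step 14 gives 26, which is formylated with DMF (buffered inverse quench) to (4S,8E,12S)-15-(furan-3-yl)-12-hydroxy-4,8,12-trimethylpentadec-8-en-2-ynal F1.
- 2-(Trimethylsilyl)ethyl propanoate F2 (from propanoyl chloride and 2-(trimethylsilyl)ethanol, pyridine) is converted with LDA at −78 °C into its lithium enolate F3.
- F3 adds to F1 to give 2-(trimethylsilyl)ethyl (6S,10E,14S)-17-(furan-3-yl)-3,14-dihydroxy-2,6,10,14-tetramethylheptadec-10-en-4-ynoate F4 (diastereomers, of no consequence).
- Dess–Martin oxidation should give 2-(trimethylsilyl)ethyl (6S,10E,14S)-17-(furan-3-yl)-14-hydroxy-2,6,10,14-tetramethyl-3-oxoheptadec-10-en-4-ynoate F5.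
- TBAF (THF, 0 °C) cleaves the silylethyl ester to the ammonium salt of 28, and catalytic AgOAc in MeCN should close it to 29 by the same 5-exo-dig anti-addition, without amine base, enolate equilibration or CO2 pressure.

Step 12. The alkylcopper may attack the γ-carbon (SN2′, giving the branched 1,1-disubstituted alkene). E geometry may be lost through σ–π–σ equilibration of the allylcopper intermediate. The tertiary alkoxide may close onto the allylic chloride in a 5-exo SN2′ fashion, or the Grignard reagent may homocouple.

The fallback is allyl sulfone alkylation followed by reductive desulfonylation. It sets out from 12 (with 21) and comes back at 23.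
- 12 with PhSO2Na (DMF, rt) should give (4S,7E)-1-(furan-3-yl)-4,8-dimethyl-9-(phenylsulfonyl)non-7-en-4-ol F6.
- n-BuLi (2.1 equiv, THF–DMPU, −78 °C) gives its dilithio alkoxide/α-sulfonyl carbanion F7.
- F7 is alkylated with 21 to (4S,7E,12S)-1-(furan-3-yl)-4,8,12-trimethyl-9-(phenylsulfonyl)-14-(trimethylsilyl)tetradec-7-en-13-yn-4-ol F8 (C9 epimers).
- PdCl2(dppp) (cat.) with LiBHEt3 (THF, 0 °C) should deliver hydride to the carbon that carried sulfur, with the alkene position and E geometry retained, to give 23.

Step 5. The furylmethyl Grignard reagent may dimerise (Wurtz-type) while it is generated. It may bond through ring C2 instead of the exocyclic CH2. The γ-alkoxide may close onto the tosylate (oxetane) before cross-coupling.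

The fallback is sulfone-anion alkylation followed by reductive desulfonylation. It sets out from 8 (with 5) and comes back at 10.
- 8 with PhSO2Na (DMF, rt) should give 3-[(phenylsulfonyl)methyl]furan F9.
- n-BuLi (THF, −78 °C) converts it into lithio-3-[(phenylsulfonyl)methyl]furan F10 (3.2 equiv, two of which hold the hydroxyls of 5 as alkoxides).
- F10 is alkylated by tosylate 5 (THF–DMPU, −78 → 0 °C) to (2E,6R)-9-(furan-3-yl)-2,6-dimethyl-9-(phenylsulfonyl)non-2-ene-1,6-diol F11 (C9 epimers; the 6R letter is a CIP change only).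
- Na(Hg), Na2HPO4, MeOH, −20 °C should remove the sulfonyl group to give 10.

**Further compounds**
F1 | step 15 | (4S,8E,12S)-15-(furan-3-yl)-12-hydroxy-4,8,12-trimethylpentadec-8-en-2-ynal | O=CC#C[C@@H](C)CCC/C(C)=C/CC[C@@](C)(O)CCCc1ccoc1
F2 | step 15 | 2-(trimethylsilyl)ethyl propanoate | CCC(=O)OCC[Si](C)(C)C
F3 | step 15 | lithium enolate of 2-(trimethylsilyl)ethyl propanoate | CC=C(O[Li])OCC[Si](C)(C)C
F4 | step 15 | 2-(trimethylsilyl)ethyl (6S,10E,14S)-17-(furan-3-yl)-3,14-dihydroxy-2,6,10,14-tetramethylheptadec-10-en-4-ynoate | C[Si](C)(C)CCOC(=O)C(C)C(O)C#C[C@@H](C)CCC/C(C)=C/CC[C@@](C)(O)CCCc1ccoc1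
F5 | step 15 | 2-(trimethylsilyl)ethyl (6S,10E,14S)-17-(furan-3-yl)-14-hydroxy-2,6,10,14-tetramethyl-3-oxoheptadec-10-en-4-ynoate | C[Si](C)(C)CCOC(=O)C(C)C(=O)C#C[C@@H](C)CCC/C(C)=C/CC[C@@](C)(O)CCCc1ccoc1
F6 | step 12 | (4S,7E)-1-(furan-3-yl)-4,8-dimethyl-9-(phenylsulfonyl)non-7-en-4-ol | O=S(=O)(C/C(C)=C/CC[C@@](C)(O)CCCc1ccoc1)c1ccccc1
F7 | step 12 | dilithio alkoxide/α-sulfonyl carbanion of F6 | [Li]C(/C(C)=C/CC[C@@](C)(O[Li])CCCc1ccoc1)S(=O)(=O)c1ccccc1
F8 | step 12 | (4S,7E,12S)-1-(furan-3-yl)-4,8,12-trimethyl-9-(phenylsulfonyl)-14-(trimethylsilyl)tetradec-7-en-13-yn-4-ol | C[Si](C)(C)C#C[C@@H](C)CCC(/C(C)=C/CC[C@@](C)(O)CCCc1ccoc1)S(=O)(=O)c1ccccc1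
F9 | step 5 | 3-[(phenylsulfonyl)methyl]furan | O=S(=O)(Cc1ccoc1)c1ccccc1
F10 | step 5 | lithio-3-[(phenylsulfonyl)methyl]furan | [Li]C(c1ccoc1)S(=O)(=O)c1ccccc1
F11 | step 5 | (2E,6R)-9-(furan-3-yl)-2,6-dimethyl-9-(phenylsulfonyl)non-2-ene-1,6-diol | OC/C(C)=C/CC[C@@](C)(O)CCC(c1ccoc1)S(=O)(=O)c1ccccc1
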